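A closed, stirred vessel holds Q and L, which combine to E, with Z also present. Percentages count against the Q charged.

| flask | Q | L | Z | remark | time |
|---|---|---|---|---|---|
| south | 1.4 M | 0.90 M | 1 M | run made earlier |  |
| north | 2.2 M | 0.90 M | 1 M | run made earlier |  |
| south-west | 1 M | 0.90 M | 2 M | run made earlier |  |
| flask | 1.0 M | 0.900 M | 1.00 M |  | 15 d |

| run | time / d | E / % | Q / % |
|---|---|---|---|
| south | 1.25 | 45.7 | 53.1 |
| south | 3.00 | 50.0 | 44.6 |
| south | 8.00 | 50.8 | 43.6 |
| south | 20.0 | 44.9 | 46.5 |
| north | 1.25 | 34.4 | 65.1 |
| north | 3.00 | 35.8 | 61.1 |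
| north | 8.00 | 36.3 | 62.7 |
| north | 20.0 | 34.7 | 63.4 |
| south-west | 1.25 | 45.9 | 52.1 |
| south-west | 3.00 | 57.6 | 36.8 |
| south-west | 8.00 | 60.6 | 28.9 |
| south-west | 20.0 | 52.8 | 31.1 |

(scatter of a reading: 0.5 percentage points)

* time up to 15 d at which E stands highest
* the amount of E, in percent of the Q charged, at that time
* earliest time at which at least nineteen twentieths of that best amount are there, in d
* latest time at which they still are, in d



Two of us read these runs differently. The first holds a balance view, in which Q + L ⇌ E comes to rest at one constant and a slow loss then trims it. The forecast is that side: “Equilibrium alone gives about 62%, and the loss trims that to about 61% near 6 d.” It puts 61% at 6 d, with the band from 3 d to 12.5 d.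

I hold a ledger view. In the flask L is the limiting reagent, so its ceiling on E starts at 90.0% of the Q charged. Let ℓ be the part of the Q that the E and Q readings do not account for. In the south run, from 8.00 d to 20.0 d, E fell 5.9 percentage points while ℓ grew 3 points. That gives a price of 1.97, the units of E given up per unit of Q lost, and as a ratio of small differences it is rough. I take the ceiling to fall by the price times ℓ.

The south-west run has the flask's Q and L but twice its Z, and at 8.00 d I reckon its ceiling at 69.3%, with E read at 60.6%. Its ℓ was already 2.00% at 1.25 d, so I expect no plateau. For the flask I commit to about 60.6%, and my judgement, without a reckoned time, is that it comes before 6 d.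

The flask gives 62.0% at 5.14 d, with the band from 2.53 d to 10.8 d. The best amount agrees with the forecast within its margin, but the times stand earlier than forecast.

    Q + L ⇌ E (K = 52.0 M⁻¹, k = 0.0690 M⁻¹ h⁻¹)
    Z + L ⇌ D (K = 0.500 M⁻¹, k = 0.0450 M⁻¹ h⁻¹)
    L + E → G (k = 0.0100 M⁻¹ h⁻¹)

At 0.465 d the flask's L was used by Q + L → E at 13 times its rate of use by L + E → G, counting the forward rate alone. At 15.0 d the reversible step relaxes with a half-life of 1.22 d, shorter than the time allowed. The balance view keeps the north run, where ℓ was read at 1.90% at 20.0 d. Taking G as ℓ, the flask's ceiling at 15.0 d comes by the rough price to 60.9%, above its E of 55.8%. A neighbour flask, the same but charged with 0.54 M of L, comes to a ceiling of 44.9% at that time, and its E stands at 42.6%.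

All runs were computed with constants of no real substance; the scatter is artificial.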